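**Plan**

- Retrosynthesis: the C1 methyl ether and the C2 silyl ether are removed to reach a bicyclic acyloin. Its cyclopentanone ring is then opened at C8–C1 and C5–C6 together, giving an open-chain keto aldehyde. The chain is cut at C1–C7 into an α-silyloxy aldehyde and elemicin, and the aldehyde goes back through an epoxy alcohol to an achiral allylic alcohol.
- Enabling feature: in ring C1–C8–C5–C6–C7 the C8 carbonyl lies between oxygen-bearing C1 (an acyloin) and quaternary C5, and C6 is β to C1. With C1 as a ketone, C8–C1 is a benzoin bond and C5–C6 a Michael bond of one keto aldehyde.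
- Forward: the chain is built linearly from pent-4-enenitrile and joined to the aryl-allyl unit. It is then closed in one flask: the seven-membered ring by Michael addition, then the one-carbon bridge by benzoin reaction, which creates the five- and six-membered rings at once.
- Stereochemistry: C2 and C3 come from Sharpless epoxidation and anti opening with methanol. C5 and C6 are set in the Michael step under their control, C7 by equilibration next to the ketone, and C1 by the geometry of the bridge.

Key step: step 10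

Remark: locants C1–C8 are those of the bicyclo[3.2.1]octan-8-one core of the target (C1 methoxy bridgehead, C2 carbinol, C3 methoxy carbon, C4 methylene, C5 allyl bridgehead, C6 methyl carbon, C7 aryl carbon). The carbon that becomes C5 is carried as a mixture of epimers in all chain intermediates, and the adducts of the fragment union are also mixtures at the future C1 and C7. This is assumed to be harmless because all these centres become trigonal before or during the key step.

**Route**

Step 1
Reactants: 1 pent-4-enenitrile; 2 (E)-1,4-dibromobut-2-ene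
Product: 3 (4E)-6-bromo-2-(prop-2-enyl)hex-4-enenitrile
Conditions: LiN(i-Pr)2, THF, −78 °C; then inverse addition to 2 (3 equiv), THF, −78 °C
Reagents that add atoms: none
Why: SN2 alkylation of the lithiated nitrile at one allylic terminus of the symmetrical dibromide (nitrile anion alkylation), with excess dibromide and inverse addition so that monoalkylation should dominate; the new centre is racemic, which does not matter because it becomes trigonal in step 10.

Step 2
Reactants: 3 (4E)-6-bromo-2-(prop-2-enyl)hex-4-enenitrile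
Product: 5 (4E)-6-hydroxy-2-(prop-2-enyl)hex-4-enenitrile, via allylic acetate 4 (not isolated)
Conditions: KOAc, DMF, rt; then MeOH, K2CO3 (cat.), rt, same flask
Reagents that add atoms: potassium acetate, CC(=O)[O-].[K+]
Why: acetate displacement of the primary allylic bromide (SN2) followed by methanolysis of the acetate should give the (E)-allylic alcohol without touching the nitrile.

Step 3
Reactants: 5 (4E)-6-hydroxy-2-(prop-2-enyl)hex-4-enenitrile
Product: 6 2-{[(2S,3S)-3-(hydroxymethyl)oxiran-2-yl]methyl}pent-4-enenitrile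
Conditions: Ti(OiPr)4 (10 mol %), L-(+)-diisopropyl tartrate (12 mol %), t-BuOOH, 4 Å MS, CH2Cl2, −20 °C
Reagents that add atoms: tert-butyl hydroperoxide, CC(C)(C)OO
Why: Sharpless asymmetric epoxidation, in which the titanium–L-(+)-tartrate catalyst delivers oxygen to one face of the (E)-allylic alcohol and so sets both epoxide carbons as (2S,3S), while the isolated terminal alkene is left alone.

Step 4
Reactants: 6 2-{[(2S,3S)-3-(hydroxymethyl)oxiran-2-yl]methyl}pent-4-enenitrile
Product: 7 2-[(2R,3S)-3,4-dihydroxy-2-methoxybutyl]pent-4-enenitrile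
Conditions: Eu(OTf)3 (10 mol %), 2,6-di-tert-butyl-4-methylpyridine (10 mol %), MeOH, rt
Reagents that add atoms: methanol, CO
Why: Lewis-acid chelation of the 2,3-epoxy alcohol should direct methanol to the epoxide carbon remote from the hydroxymethyl group (C-3-selective epoxide opening), and the anti opening converts the trans-epoxide into the erythro methoxy diol, which fixes the future C3 (methoxy) and C2 (hydroxyl) in their final configurations.

Step 5
Reactants: 7 2-[(2R,3S)-3,4-dihydroxy-2-methoxybutyl]pent-4-enenitrile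
Product: 8 2-[(2R,3S)-2-methoxy-3,4-bis(triethylsilyloxy)butyl]pent-4-enenitrile
Conditions: Et3SiCl (2.5 equiv), imidazole, DMAP (cat.), CH2Cl2, 0 °C to rt
Reagents that add atoms: chlorotriethylsilane, CC[Si](Cl)(CC)CC
Why: standard silylation of both hydroxyl groups, which prepares the selective oxidation of step 6.

Step 6
Reactants: 8 2-[(2R,3S)-2-methoxy-3,4-bis(triethylsilyloxy)butyl]pent-4-enenitrile
Product: 9 2-[(2R,3R)-2-methoxy-4-oxo-3-(triethylsilyloxy)butyl]pent-4-enenitrile
Conditions: (COCl)2, DMSO, CH2Cl2, −78 to −40 °C; then Et3N, −78 to 0 °C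
Reagents that add atoms: none
Why: under Swern conditions a primary triethylsilyl ether is cleaved and oxidised in situ whereas the secondary one survives (selective oxidative desilylation), so the α-silyloxy aldehyde should form in one operation.

Step 7
Reactants: 9 2-[(2R,3R)-2-methoxy-4-oxo-3-(triethylsilyloxy)butyl]pent-4-enenitrile; 10 elemicin (5-allyl-1,2,3-trimethoxybenzene)
Product: 13 2-[(2R,3S)-4-hydroxy-2-methoxy-3-(triethylsilyloxy)-5-(3,4,5-trimethoxyphenyl)hept-6-enyl]pent-4-enenitrile, via [(2E)-3-(3,4,5-trimethoxyphenyl)prop-2-enyl]lithium 11 (not isolated), via tri(propan-2-yloxy)[(2E)-3-(3,4,5-trimethoxyphenyl)prop-2-enyl]titanium 12 (not isolated)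
Conditions: 10, sec-BuLi, THF, −78 °C; ClTi(OiPr)3, −78 °C; then 9, −78 to −40 °C; aq. NH4Cl
Reagents that add atoms: none
Why: allylic deprotonation of the allylarene, transmetalation to the allyltitanium and addition to the aldehyde through a six-membered transition state at the aryl-bearing γ-carbon (γ-selective allyltitanation) should join the fragments at the future C1–C7 bond; the two new centres form as a mixture and are both erased in step 9.

Step 8
Reactants: 13 2-[(2R,3S)-4-hydroxy-2-methoxy-3-(triethylsilyloxy)-5-(3,4,5-trimethoxyphenyl)hept-6-enyl]pent-4-enenitrile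
Product: 15 (4R,5S)-6-hydroxy-4-methoxy-2-(prop-2-enyl)-5-(triethylsilyloxy)-7-(3,4,5-trimethoxyphenyl)non-8-enal, via primary aldimine 14 (not isolated)
Conditions: i-Bu2AlH (3 equiv), CH2Cl2, −78 °C; aq. KNaC4H4O6, then pH 4 tartrate buffer, 0 °C
Reagents that add atoms: water, O
Why: i-Bu2AlH adds once to the nitrile and the resulting imine is hydrolysed to the aldehyde on work-up (nitrile-to-aldehyde reduction), while the secondary hydroxyl is only deprotonated and the silyl ether and alkenes are inert.

Step 9
Reactants: 15 (4R,5S)-6-hydroxy-4-methoxy-2-(prop-2-enyl)-5-(triethylsilyloxy)-7-(3,4,5-trimethoxyphenyl)non-8-enal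
Product: 17 (4R,5R,7E)-4-methoxy-6-oxo-2-(prop-2-enyl)-5-(triethylsilyloxy)-7-(3,4,5-trimethoxyphenyl)non-7-enal, via β,γ-unsaturated keto aldehyde 16 (not isolated)
Conditions: Dess–Martin periodinane, CH2Cl2, 0 °C to rt; aq. NaHCO3/Na2S2O3 wash; then Et3N (0.2 equiv), CH2Cl2, rt
Reagents that add atoms: none
Why: Dess–Martin oxidation gives an α-aryl β,γ-unsaturated ketone whose doubly activated C–H is removed by the amine, so the double bond should move into conjugation and settle as the more stable (E)-enone (acyl trans to methyl).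

Step 10
Reactants: 17 (4R,5R,7E)-4-methoxy-6-oxo-2-(prop-2-enyl)-5-(triethylsilyloxy)-7-(3,4,5-trimethoxyphenyl)non-7-enal
Product: 19 (1R,2R,3R,5S,6S,7R)-1-hydroxy-3-methoxy-6-methyl-5-(prop-2-enyl)-2-(triethylsilyloxy)-7-(3,4,5-trimethoxyphenyl)bicyclo[3.2.1]octan-8-one, via cycloheptanone aldehyde 18 (not isolated)
Conditions: pyrrolidine (20 mol %), PhCO2H (20 mol %), CHCl3, 23 °C; then 2-(pentafluorophenyl)-6,7-dihydro-5H-pyrrolo[2,1-c][1,2,4]triazol-2-ium tetrafluoroborate (20 mol %), NaOAc (20 mol %), 40 °C, same flask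
Reagents that add atoms: none
Why: Proposed new method: relay catalysis in which the pyrrolidine enamine of the α-branched aldehyde attacks the β-carbon of the tethered (E)-enone (C5–C6 bond), and the aldehyde of the resulting cycloheptanone 18, which can no longer form an enamine, is turned by the triazolylidene into a Breslow acyl-anion equivalent that adds across the ring to the ketone (C8–C1 bond); the closest known reaction types are the amine/carbene Michael–crossed-benzoin cascade to α-hydroxycyclopentanones and the carbene-catalysed aldehyde–ketone benzoin to bridged acyloins, neither of which has been shown with a 7-endo Michael step or an α-quaternary aldehyde. The seven-membered ring closes 7-endo-trig, and the benzoin then closes the cyclopentanone (5-exo-trig) and the cyclohexanone (6-exo-trig) together by one transannular attack on the C1 carbonyl. C5 is expected to be set by the C2/C3 stereocentres of the tether, which should sit pseudo-equatorial in the closing ring so that the later chair cyclohexanone carries an equatorial C3 methoxy group; C6 by an open transition state in which the bulky aminomethylene end of the enamine points away from the enone and the allyl group lies over it, which places the methyl of the (E)-enone cis to C4 (endo); C7 by equilibration α to the ketone in 18 to the trans aryl/methyl arrangement; and C1 by geometry, since the one-carbon bridge can span only one face. The step needs the Michael addition to precede carbene chemistry and to outrun loss of methanol or epimerisation next to the ketone: the carbene precursor is added only after 17 is consumed, the reversible 5-exo aldol of the enamine onto the ketone is a non-productive equilibrium, and only carboxylate bases are present.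

Step 11
Reactants: 19 (1R,2R,3R,5S,6S,7R)-1-hydroxy-3-methoxy-6-methyl-5-(prop-2-enyl)-2-(triethylsilyloxy)-7-(3,4,5-trimethoxyphenyl)bicyclo[3.2.1]octan-8-one
Product: 20 (1R,2R,3R,5S,6S,7R)-1,3-dimethoxy-6-methyl-5-(prop-2-enyl)-2-(triethylsilyloxy)-7-(3,4,5-trimethoxyphenyl)bicyclo[3.2.1]octan-8-one
Conditions: MeOTf, 2,6-di-tert-butyl-4-methylpyridine, CH2Cl2, 0 °C to rt
Reagents that add atoms: methyl trifluoromethanesulfonate, COS(=O)(=O)C(F)(F)F
Why: O-methylation of the tertiary bridgehead hydroxyl with methyl triflate under hindered-pyridine buffering keeps the medium neutral and should avoid the alkoxide-induced α-ketol rearrangement; no stereocentre is touched.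

Step 12
Reactants: 20 (1R,2R,3R,5S,6S,7R)-1,3-dimethoxy-6-methyl-5-(prop-2-enyl)-2-(triethylsilyloxy)-7-(3,4,5-trimethoxyphenyl)bicyclo[3.2.1]octan-8-one
Product: 21 (1R,2R,3R,5S,6S,7R)-2-hydroxy-1,3-dimethoxy-6-methyl-5-(prop-2-enyl)-7-(3,4,5-trimethoxyphenyl)bicyclo[3.2.1]octan-8-one
Conditions: HF·pyridine, pyridine, THF, 0 °C to rt
Reagents that add atoms: none
Why: fluoride cleavage of the secondary triethylsilyl ether under buffered, non-basic conditions should free the C2 hydroxyl without epimerisation or skeletal change.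

**Compound list**

1 | pent-4-enenitrile | C=CCCC#N | starting material
2 | (E)-1,4-dibromobut-2-ene | BrC/C=C/CBr | starting material
3 | (4E)-6-bromo-2-(prop-2-enyl)hex-4-enenitrile (racemic) | N#CC(CC=C)C/C=C/CBr | intermediate
4 | (2E)-5-cyanoocta-2,7-dienyl acetate (racemic, not isolated) | CC(=O)OC/C=C/CC(C#N)CC=C | intermediate
5 | (4E)-6-hydroxy-2-(prop-2-enyl)hex-4-enenitrile (racemic) | N#CC(CC=C)C/C=C/CO | intermediate
6 | 2-{[(2S,3S)-3-(hydroxymethyl)oxiran-2-yl]methyl}pent-4-enenitrile (epimers at the nitrile α-carbon) | N#CC(CC=C)C[C@@H]1O[C@H]1CO | intermediate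
7 | 2-[(2R,3S)-3,4-dihydroxy-2-methoxybutyl]pent-4-enenitrile (epimers at the nitrile α-carbon) | N#CC(CC=C)C[C@@H](OC)[C@@H](O)CO | intermediate
8 | 2-[(2R,3S)-2-methoxy-3,4-bis(triethylsilyloxy)butyl]pent-4-enenitrile (epimers at the nitrile α-carbon) | N#CC(CC=C)C[C@@H](OC)[C@@H](O[Si](CC)(CC)CC)CO[Si](CC)(CC)CC | intermediate
9 | 2-[(2R,3R)-2-methoxy-4-oxo-3-(triethylsilyloxy)butyl]pent-4-enenitrile (epimers at the nitrile α-carbon) | N#CC(CC=C)C[C@@H](OC)[C@@H](O[Si](CC)(CC)CC)C=O | intermediate
10 | elemicin, 5-allyl-1,2,3-trimethoxybenzene | C=CCc1cc(OC)c(OC)c(OC)c1 | starting material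
11 | [(2E)-3-(3,4,5-trimethoxyphenyl)prop-2-enyl]lithium (not isolated) | [Li]C/C=C/c1cc(OC)c(OC)c(OC)c1 | intermediate
12 | tri(propan-2-yloxy)[(2E)-3-(3,4,5-trimethoxyphenyl)prop-2-enyl]titanium (not isolated) | CC(C)O[Ti](OC(C)C)(OC(C)C)C/C=C/c1cc(OC)c(OC)c(OC)c1 | intermediate
13 | 2-[(2R,3S)-4-hydroxy-2-methoxy-3-(triethylsilyloxy)-5-(3,4,5-trimethoxyphenyl)hept-6-enyl]pent-4-enenitrile (mixture at the nitrile α-carbon and at side-chain C-4 and C-5) | N#CC(CC=C)C[C@@H](OC)[C@@H](O[Si](CC)(CC)CC)C(O)C(C=C)c1cc(OC)c(OC)c(OC)c1 | intermediate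
14 | (4R,5S)-1-imino-4-methoxy-2-(prop-2-enyl)-5-(triethylsilyloxy)-7-(3,4,5-trimethoxyphenyl)non-8-en-6-ol (mixture at C-2, C-6, C-7; not isolated) | N=CC(CC=C)C[C@@H](OC)[C@@H](O[Si](CC)(CC)CC)C(O)C(C=C)c1cc(OC)c(OC)c(OC)c1 | intermediate
15 | (4R,5S)-6-hydroxy-4-methoxy-2-(prop-2-enyl)-5-(triethylsilyloxy)-7-(3,4,5-trimethoxyphenyl)non-8-enal (mixture at C-2, C-6, C-7) | O=CC(CC=C)C[C@@H](OC)[C@@H](O[Si](CC)(CC)CC)C(O)C(C=C)c1cc(OC)c(OC)c(OC)c1 | intermediate
16 | (4R,5R)-4-methoxy-6-oxo-2-(prop-2-enyl)-5-(triethylsilyloxy)-7-(3,4,5-trimethoxyphenyl)non-8-enal (mixture at C-2 and C-7; not isolated) | O=CC(CC=C)C[C@@H](OC)[C@@H](O[Si](CC)(CC)CC)C(=O)C(C=C)c1cc(OC)c(OC)c(OC)c1 | intermediate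
17 | (4R,5R,7E)-4-methoxy-6-oxo-2-(prop-2-enyl)-5-(triethylsilyloxy)-7-(3,4,5-trimethoxyphenyl)non-7-enal (epimers at C-2) | O=CC(CC=C)C[C@@H](OC)[C@@H](O[Si](CC)(CC)CC)C(=O)/C(=C/C)c1cc(OC)c(OC)c(OC)c1 | intermediate
18 | (1S,2S,3R,5R,6R)-6-methoxy-2-methyl-4-oxo-1-(prop-2-enyl)-5-(triethylsilyloxy)-3-(3,4,5-trimethoxyphenyl)cycloheptane-1-carbaldehyde (not isolated) | C=CC[C@]1(C=O)C[C@@H](OC)[C@@H](O[Si](CC)(CC)CC)C(=O)[C@@H](c2cc(OC)c(OC)c(OC)c2)[C@@H]1C | intermediate
19 | (1R,2R,3R,5S,6S,7R)-1-hydroxy-3-methoxy-6-methyl-5-(prop-2-enyl)-2-(triethylsilyloxy)-7-(3,4,5-trimethoxyphenyl)bicyclo[3.2.1]octan-8-one | C=CC[C@@]12C[C@@H](OC)[C@@H](O[Si](CC)(CC)CC)[C@@](O)(C1=O)[C@@H](c1cc(OC)c(OC)c(OC)c1)[C@@H]2C | intermediate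
20 | (1R,2R,3R,5S,6S,7R)-1,3-dimethoxy-6-methyl-5-(prop-2-enyl)-2-(triethylsilyloxy)-7-(3,4,5-trimethoxyphenyl)bicyclo[3.2.1]octan-8-one | C=CC[C@@]12C[C@@H](OC)[C@@H](O[Si](CC)(CC)CC)[C@@](OC)(C1=O)[C@@H](c1cc(OC)c(OC)c(OC)c1)[C@@H]2C | intermediate
21 | (1R,2R,3R,5S,6S,7R)-2-hydroxy-1,3-dimethoxy-6-methyl-5-(prop-2-enyl)-7-(3,4,5-trimethoxyphenyl)bicyclo[3.2.1]octan-8-one | C=CC[C@@]12C[C@@H](OC)[C@@H](O)[C@@](OC)(C1=O)[C@@H](c1cc(OC)c(OC)c(OC)c1)[C@@H]2C | target

**Summary**

Total step count: 12. Longest linear sequence: 12 steps, from pent-4-enenitrile 1; elemicin 10 enters as a purchased fragment in step 7.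

**Steps most likely to fail**

Step 10. The 7-endo Michael closure may fail to compete with the reversible aldol and aza-Michael equilibria, or may proceed with poor facial selectivity at C5 or C6. The carbene may add too slowly to the neopentyl aldehyde, and base may cause loss of methanol or epimerisation next to the ketone. The fallback sets out from 17 and comes back at 19, replacing amine and carbene catalysis by Lewis-acid and ketyl chemistry with isolation of each stage. Compound 17 is converted (TMSOTf, Et3N, CH2Cl2, −78 °C) into the aldehyde-derived trimethylsilyl enol ether F1. TiCl4-promoted intramolecular Mukaiyama–Michael addition (CH2Cl2, −78 °C) and aqueous work-up should give cycloheptanone aldehyde 18, now isolated. SmI2 (THF, t-BuOH, −78 °C to rt) then joins the aldehyde and ketone carbons by ketyl pinacol coupling to give the bicyclic 1,8-diol F2. Parikh–Doering oxidation (SO3·pyridine, DMSO, i-Pr2NEt) of the secondary C8 carbinol returns 19.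

Step 11. The hindered tertiary hydroxyl may not react, or adventitious acid may cause α-ketol rearrangement or silyl loss. The fallback sets out from 19 and comes back at 20, introducing the methyl group in two stages through a thioacetal. Pummerer-type alkylation (DMSO, Ac2O, AcOH, rt) should give the methylthiomethyl ether F3. Desulfurisation with acetone-deactivated Raney Ni (EtOH, rt), which should spare the allyl group, gives 20.

Step 7. Ring lithiation of the electron-rich arene may compete with allylic deprotonation, the allylmetal may attack through its α-terminus, or the sensitive α-silyloxy aldehyde may be enolised. The fallback sets out from 9 and comes back at 17, building the enone from a benzyl nucleophile and acetaldehyde. 3,4,5-Trimethoxybenzylmagnesium chloride F4 (from the commercial benzyl chloride and Mg, Et2O) adds to 9 at −78 °C to give carbinol F5. Dess–Martin oxidation gives benzyl ketone F6. Piperidinium acetate-catalysed condensation with acetaldehyde at the benzylic methylene (toluene, 4 Å MS, sealed tube) should give the (E)-cyano enone F7. Excess i-Bu2AlH (CH2Cl2, −78 °C, hydrolytic work-up) reduces ketone and nitrile to the allylic alcohol aldehyde F8. MnO2 (CH2Cl2, rt) reoxidises the allylic alcohol and returns 17.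

Further compounds
F1 | step 10 | (4R,5R,7E)-4-methoxy-2-(prop-2-enyl)-5-(triethylsilyloxy)-7-(3,4,5-trimethoxyphenyl)-1-(trimethylsilyloxy)nona-1,7-dien-6-one (E/Z mixture at the enol ether) | C[Si](C)(C)OC=C(CC=C)C[C@@H](OC)[C@@H](O[Si](CC)(CC)CC)C(=O)/C(=C/C)c1cc(OC)c(OC)c(OC)c1
F2 | step 10 | 8-hydroxy analogue of 19: 3-methoxy-6-methyl-5-(prop-2-enyl)-2-(triethylsilyloxy)-7-(3,4,5-trimethoxyphenyl)bicyclo[3.2.1]octane-1,8-diol, ring configurations as in 19, either C-8 epimer | C=CC[C@@]12C[C@@H](OC)[C@@H](O[Si](CC)(CC)CC)[C@@](O)(C1O)[C@@H](c1cc(OC)c(OC)c(OC)c1)[C@@H]2C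
F3 | step 11 | (1R,2R,3R,5S,6S,7R)-3-methoxy-6-methyl-1-[(methylsulfanyl)methoxy]-5-(prop-2-enyl)-2-(triethylsilyloxy)-7-(3,4,5-trimethoxyphenyl)bicyclo[3.2.1]octan-8-one | C=CC[C@@]12C[C@@H](OC)[C@@H](O[Si](CC)(CC)CC)[C@@](OCSC)(C1=O)[C@@H](c1cc(OC)c(OC)c(OC)c1)[C@@H]2C
F4 | step 7 | 3,4,5-trimethoxybenzylmagnesium chloride | Cl[Mg]Cc1cc(OC)c(OC)c(OC)c1
F5 | step 7 | 2-[(2R,3S)-4-hydroxy-2-methoxy-3-(triethylsilyloxy)-5-(3,4,5-trimethoxyphenyl)pentyl]pent-4-enenitrile (mixture at the nitrile α-carbon and the carbinol) | N#CC(CC=C)C[C@@H](OC)[C@@H](O[Si](CC)(CC)CC)C(O)Cc1cc(OC)c(OC)c(OC)c1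
F6 | step 7 | 2-[(2R,3R)-2-methoxy-4-oxo-3-(triethylsilyloxy)-5-(3,4,5-trimethoxyphenyl)pentyl]pent-4-enenitrile | N#CC(CC=C)C[C@@H](OC)[C@@H](O[Si](CC)(CC)CC)C(=O)Cc1cc(OC)c(OC)c(OC)c1
F7 | step 7 | 2-[(2R,3R,5E)-2-methoxy-4-oxo-3-(triethylsilyloxy)-5-(3,4,5-trimethoxyphenyl)hept-5-enyl]pent-4-enenitrile | N#CC(CC=C)C[C@@H](OC)[C@@H](O[Si](CC)(CC)CC)C(=O)/C(=C/C)c1cc(OC)c(OC)c(OC)c1
F8 | step 7 | (4R,5S,7E)-6-hydroxy-4-methoxy-2-(prop-2-enyl)-5-(triethylsilyloxy)-7-(3,4,5-trimethoxyphenyl)non-7-enal (mixture at C-2 and C-6) | O=CC(CC=C)C[C@@H](OC)[C@@H](O[Si](CC)(CC)CC)C(O)/C(=C/C)c1cc(OC)c(OC)c(OC)c1
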